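**Retrosynthetic overview**
1. Target ⇐ twofold C7–H hydroxylation (iridium-catalysed borylation, then oxidation) of the 7,7''-dideoxy bis-flavanone; no protecting groups are used.
2. C3–C3'' bond ⇐ oxidative homocoupling of two molecules of the enol silane of (S)-5,4'-dimethoxyflavanone; with each half bonding anti to its C2 aryl group, the homochiral monomer gives the C2-symmetric trans,trans dimer.
3. Flavanone heterocycle ⇐ key ring expansion: (S)-4-aryl-oxetan-2-one → chroman-4-one by insertion of the C1–C2 unit of 2-fluoro-6-methoxyphenyllithium into the acyl–O bond (addition, ring opening, intramolecular SNAr).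
4. β-Lactone ⇐ β-hydroxy acid ⇐ asymmetric transfer hydrogenation of the aroylacetate made from anisole and methyl malonyl chloride; the aryl anion comes from 3-fluorophenol.
5. Ring order: the four-membered lactone is made first and expanded to the six-membered ring C of each half; rings A and B enter as intact benzene rings.

Assumption: the SMILES is read as the (2S,3R,2''S,3''R) isomer (both halves 2,3-trans, C2-symmetric); systematic names use bichromane locants with single primes.

**Route**

Step 1
Reactants: 1 anisole; 2 methyl 3-chloro-3-oxopropanoate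
Product: 3 methyl 3-(4-methoxyphenyl)-3-oxopropanoate
Conditions: AlCl3 (2.2 equiv), CH2Cl2, 0 → 23 °C
Reagents that add atoms: none
Why: Friedel–Crafts acylation of the activated arene goes para to the methoxy group because the bulky acylium–AlCl3 complex avoids the ortho position, and no stereocentre is formed.

Step 2
Reactants: 3 methyl 3-(4-methoxyphenyl)-3-oxopropanoate
Product: 5 (S)-3-hydroxy-3-(4-methoxyphenyl)propanoic acid, via hydroxy ester 4 (not isolated)
Conditions: RuCl[(S,S)-TsDPEN](p-cymene) (0.5 mol%), HCO2H/Et3N 5:2, 40 °C; then LiOH, THF/H2O, 0 °C; then 1 M HCl to pH 3, 0 °C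
Reagents that add atoms: lithium hydroxide, [Li+].[OH-]
Why: Noyori asymmetric transfer hydrogenation of the aryl ketone sets the (S) carbinol centre through the CH/π-controlled six-membered hydride-transfer transition state of the (S,S) catalyst (the sense known for acetophenone), and cold saponification then frees the acid without touching that centre.

Step 3
Reactants: 5 (S)-3-hydroxy-3-(4-methoxyphenyl)propanoic acid
Product: 6 (S)-4-(4-methoxyphenyl)oxetan-2-one
Conditions: PhSO2Cl, pyridine, 0 °C; cold work-up, used at once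
Reagents that add atoms: none
Why: Adam-type β-lactonisation activates the carboxyl group as a mixed sulfonic anhydride so that the hydroxyl oxygen is the nucleophile, which retains the C–O stereocentre because no bond to it is broken (the lactone is kept cold to prevent decarboxylation).

Step 4
Reactants: 7 3-fluorophenol
Product: 8 1-fluoro-3-methoxybenzene
Conditions: MeI, K2CO3, acetone, 56 °C
Reagents that add atoms: iodomethane, CI
Why: Williamson O-methylation of the phenoxide is fast and chemoselective, and this methyl ether becomes the 5-OMe group of each half.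

Step 5
Reactants: 8 1-fluoro-3-methoxybenzene; 6 (S)-4-(4-methoxyphenyl)oxetan-2-one
Product: 11 (S)-5-methoxy-2-(4-methoxyphenyl)chroman-4-one, via aryllithium 9 (not isolated), via lithium alkoxide 10 (not isolated)
Conditions: 8, n-BuLi (1.05 equiv), THF, −78 °C, 1 h; then 6, −78 °C, 1 h; then DMPU, −78 → 23 °C
Reagents that add atoms: none
Why: Proposed new method: an anionic two-atom ring expansion of a β-lactone (oxetan-2-one → chroman-4-one) in which the aryllithium from fluorine/methoxy-directed ortho-lithiation of 8 adds to the strained lactone carbonyl, the adduct collapses with acyl–oxygen cleavage to a hindered (hence mono-adding) ketone and a lithium alkoxide, and that alkoxide displaces the fluoride ortho to the new ketone by intramolecular SNAr, so the two aromatic carbons are inserted into the O–C(=O) bond while the C2–O bond is never broken and the (S) centre is carried over with retention; the closest known reactions are the acyl-selective opening of β-lactones by organolithiums to β-hydroxy ketones, SNAr ring closures of alkoxides onto 2-fluoroaryl ketones, and the acid-mediated Fries-type ring expansion of N-aryl β-lactams to 2,3-dihydroquinolin-4-ones.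

Step 6
Reactants: 11 (S)-5-methoxy-2-(4-methoxyphenyl)chroman-4-one (first molecule); 11 (S)-5-methoxy-2-(4-methoxyphenyl)chroman-4-one (second molecule)
Product: 13 (2S,2'S,3R,3'R)-5,5'-dimethoxy-2,2'-bis(4-methoxyphenyl)-[3,3'-bichromane]-4,4'-dione, via enol silane 12 (not isolated)
Conditions: 11 (2 equiv per equiv of 13), TMSOTf, Et3N, CH2Cl2, 0 °C; solvent switch to pentane, filtration; then Ag2O (1 equiv per 2 equiv of 12), DMSO, 65 °C
Reagents that add atoms: none
Why: Two molecules of 11 are each converted by soft enolisation into enol silane 12, which avoids the free enolate that would open the pyranone by retro-oxa-Michael elimination, and Ito–Saegusa-type oxidative homocoupling of the two enol silanes with Ag2O joins C3 to C3' on the face anti to the pseudo-equatorial C2 aryl group of each half, which sets both new centres 2,3-trans (3R,3'R) while any (R) monomer ends up in a separable meso diastereomer.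

Step 7
Reactants: 13 (2S,2'S,3R,3'R)-5,5'-dimethoxy-2,2'-bis(4-methoxyphenyl)-[3,3'-bichromane]-4,4'-dione
Product: 15 4',4''',5,5''-tetramethylchamaejasmin [(2S,2'S,3R,3'R)-7,7'-dihydroxy-5,5'-dimethoxy-2,2'-bis(4-methoxyphenyl)-[3,3'-bichromane]-4,4'-dione], via bis(boronate) 14 (not isolated)
Conditions: [Ir(OMe)(cod)]2 (3 mol%), 4,4'-di-tert-butyl-2,2'-bipyridine (6 mol%), B2pin2 (2.4 equiv), THF, 80 °C; then KHSO5 (as Oxone, 2KHSO5·KHSO4·K2SO4), acetone/H2O, 0 → 23 °C
Reagents that add atoms: potassium peroxymonosulfate, [K+].[O-]S(=O)(=O)OO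
Why: Iridium-catalysed aromatic C–H borylation is sterically controlled and on each ring A only C7–H has no ortho substituent (C6–H and C8–H flank OMe and the ring oxygen, and every C–H of the para-disubstituted anisyl rings is ortho-blocked), and the boronate is then oxidised to the phenol at the same carbon under near-neutral conditions that leave the ketones and the C2/C3 stereocentres untouched.

**Compound list**
1 | anisole | COc1ccccc1 | starting material
2 | methyl 3-chloro-3-oxopropanoate (methyl malonyl chloride) | COC(=O)CC(Cl)=O | starting material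
3 | methyl 3-(4-methoxyphenyl)-3-oxopropanoate | COC(=O)CC(=O)c1ccc(OC)cc1 | intermediate
4 | methyl (S)-3-hydroxy-3-(4-methoxyphenyl)propanoate | COC(=O)C[C@H](O)c1ccc(OC)cc1 | intermediate
5 | (S)-3-hydroxy-3-(4-methoxyphenyl)propanoic acid | OC(=O)C[C@H](O)c1ccc(OC)cc1 | intermediate
6 | (S)-4-(4-methoxyphenyl)oxetan-2-one | COc1ccc([C@H]2OC(=O)C2)cc1 | intermediate
7 | 3-fluorophenol | Oc1cccc(F)c1 | starting material
8 | 1-fluoro-3-methoxybenzene | COc1cccc(F)c1 | intermediate
9 | (2-fluoro-6-methoxyphenyl)lithium | [Li]c1c(F)cccc1OC | intermediate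
10 | lithium (S)-3-(2-fluoro-6-methoxyphenyl)-1-(4-methoxyphenyl)-3-oxopropan-1-olate | [Li+].[O-][C@@H](CC(=O)c1c(F)cccc1OC)c1ccc(OC)cc1 | intermediate
11 | (S)-5-methoxy-2-(4-methoxyphenyl)chroman-4-one | COc1ccc([C@H]2Oc3cccc(OC)c3C(=O)C2)cc1 | intermediate
12 | trimethyl{[(2S)-5-methoxy-2-(4-methoxyphenyl)-2H-chromen-4-yl]oxy}silane | COc1ccc([C@H]2Oc3cccc(OC)c3C(O[Si](C)(C)C)=C2)cc1 | intermediate
13 | (2S,2'S,3R,3'R)-5,5'-dimethoxy-2,2'-bis(4-methoxyphenyl)-[3,3'-bichromane]-4,4'-dione | COc1ccc([C@H]2Oc3cccc(OC)c3C(=O)[C@@H]2[C@H]2C(=O)c3c(OC)cccc3O[C@@H]2c2ccc(OC)cc2)cc1 | intermediate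
14 | (2S,2'S,3R,3'R)-5,5'-dimethoxy-2,2'-bis(4-methoxyphenyl)-7,7'-bis(4,4,5,5-tetramethyl-1,3,2-dioxaborolan-2-yl)-[3,3'-bichromane]-4,4'-dione | COc1ccc([C@H]2Oc3cc(B4OC(C)(C)C(C)(C)O4)cc(OC)c3C(=O)[C@@H]2[C@H]2C(=O)c3c(OC)cc(B4OC(C)(C)C(C)(C)O4)cc3O[C@@H]2c2ccc(OC)cc2)cc1 | intermediate
15 | 4',4''',5,5''-tetramethylchamaejasmin | COc1ccc([C@H]2Oc3cc(O)cc(OC)c3C(=O)[C@@H]2[C@H]2C(=O)c3c(OC)cc(O)cc3O[C@@H]2c2ccc(OC)cc2)cc1 | target

**Step count**
Total steps: 7. Longest linear sequence: 6 (steps 1, 2, 3, 5, 6, 7).

**Steps most likely to fail, with fallbacks**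

Step 5 (the new ring expansion). The risks are enolisation and β-elimination of 6 by the basic aryllithium, and retro-aldol of 10 before ring closure. The fallback uses known chemistry, sets out from 5 and comes back at 11. Acid 5 is coupled with MeNH(OMe)·HCl (EDC·HCl, N-methylmorpholine, CH2Cl2) to give the Weinreb amide (S)-3-hydroxy-N-methoxy-3-(4-methoxyphenyl)-N-methylpropanamide F1. This is silylated (TBSCl, imidazole, DMF) to (S)-3-[(tert-butyldimethylsilyl)oxy]-N-methoxy-3-(4-methoxyphenyl)-N-methylpropanamide F2. Addition of 9 (from 8 and n-BuLi, THF, −78 °C) gives the ketone (S)-3-[(tert-butyldimethylsilyl)oxy]-1-(2-fluoro-6-methoxyphenyl)-3-(4-methoxyphenyl)propan-1-one F3. Bu4NF in THF (0 → 23 °C) then removes the silyl group and the freed alkoxide closes the ring by intramolecular SNAr to give 11.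

Step 6 (oxidative homocoupling). The risks are low conversion when two hindered secondary centres must meet intermolecularly, and C3 epimer mixtures. The fallback sets out from 11 and comes back at 13. Two molecules of 11 are tied together with iPr2Si(OTf)2 (0.5 equiv) and Et3N in CH2Cl2 as the silicon-tethered bis(enol ether) bis{[(2S)-5-methoxy-2-(4-methoxyphenyl)-2H-chromen-4-yl]oxy}di(propan-2-yl)silane F4. Intramolecular oxidative coupling with (NH4)2Ce(NO3)6 and NaHCO3 in MeCN at −10 °C (short contact time, to spare the anisyl groups) then gives 13 after loss of the tether.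

Step 7 (late double C–H hydroxylation). The risks are incomplete double borylation of the crowded dimer and competing borylation ortho to OMe on the anisyl rings. The fallback sets out from 11 and comes back at 14. Monomer 11 is borylated under the same iridium catalysis with B2pin2 (1.1 equiv) to give (S)-5-methoxy-2-(4-methoxyphenyl)-7-(4,4,5,5-tetramethyl-1,3,2-dioxaborolan-2-yl)chroman-4-one F5, which is purified. It is converted (TMSOTf, Et3N, CH2Cl2, 0 °C) into the enol silane trimethyl{[(2S)-5-methoxy-2-(4-methoxyphenyl)-7-(4,4,5,5-tetramethyl-1,3,2-dioxaborolan-2-yl)-2H-chromen-4-yl]oxy}silane F6, and two molecules of it are homocoupled with Ag2O in DMSO to give 14. Oxidation with KHSO5 as in the second stage of step 7 then gives 15.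

**Further compounds**
F1 | step 5 | (S)-3-hydroxy-N-methoxy-3-(4-methoxyphenyl)-N-methylpropanamide | CON(C)C(=O)C[C@H](O)c1ccc(OC)cc1
F2 | step 5 | (S)-3-[(tert-butyldimethylsilyl)oxy]-N-methoxy-3-(4-methoxyphenyl)-N-methylpropanamide | CON(C)C(=O)C[C@H](O[Si](C)(C)C(C)(C)C)c1ccc(OC)cc1
F3 | step 5 | (S)-3-[(tert-butyldimethylsilyl)oxy]-1-(2-fluoro-6-methoxyphenyl)-3-(4-methoxyphenyl)propan-1-one | COc1cccc(F)c1C(=O)C[C@H](O[Si](C)(C)C(C)(C)C)c1ccc(OC)cc1
F4 | step 6 | bis{[(2S)-5-methoxy-2-(4-methoxyphenyl)-2H-chromen-4-yl]oxy}di(propan-2-yl)silane | COc1ccc([C@H]2Oc3cccc(OC)c3C(O[Si](C(C)C)(C(C)C)OC3=C[C@@H](c4ccc(OC)cc4)Oc4cccc(OC)c34)=C2)cc1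
F5 | step 7 | (S)-5-methoxy-2-(4-methoxyphenyl)-7-(4,4,5,5-tetramethyl-1,3,2-dioxaborolan-2-yl)chroman-4-one | COc1ccc([C@H]2Oc3cc(B4OC(C)(C)C(C)(C)O4)cc(OC)c3C(=O)C2)cc1
F6 | step 7 | trimethyl{[(2S)-5-methoxy-2-(4-methoxyphenyl)-7-(4,4,5,5-tetramethyl-1,3,2-dioxaborolan-2-yl)-2H-chromen-4-yl]oxy}silane | COc1ccc([C@H]2Oc3cc(B4OC(C)(C)C(C)(C)O4)cc(OC)c3C(O[Si](C)(C)C)=C2)cc1
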